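**Retrosynthetic overview**

Atom labels: ring A = C1 (bears the exocyclic CH2), C2, C3, C4 (CHBr), C5 (CMe2), C6 (spiro); ring B = C6, C7, C8, C9 (CMeBr), C10 (CHCl), C11.
The strategy rests on ring B: C6, C7, C10 and C11 are taken as a spiro cyclobutanone (C10 = carbonyl) enlarged by the two carbons C8 and C9 of a propyne unit; nickel-catalysed insertion of 1-(trimethylsilyl)propyne into one acyl–CH2 bond forms C9–C10 and C7–C8, closes ring B and creates the C6 stereocentre.
The trans C9–Br/C10–Cl pair goes back to the C9=C10 alkene (epoxide on the face cis to C5, chloride at C10 with inversion, bromide at C9 with retention through a chloronium ion), and this alkene to the insertion product by protodesilylation, conjugate reduction/enol triflate formation and formate reduction.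
The cyclobutanone carries ring A complete, with C4–Br and with C1 already as the methylene (a ring A ketone would be reduced by the hydride of step 13 and could not be methylenated selectively later); ring A is closed onto the purchased four-membered ring by a bromonium-ion cyclisation (C5–C6) whose bromonium comes from an enantioenriched prenol bromochloride that fixes C4.
Ring order: cyclobutane (bought) → ring A (step 8) → ring B by two-carbon ring enlargement (step 11).

Key step: step 11

Remark (assumption): both antipodes of the chiral ligands of steps 4 and 11 are available; the one giving (R) at C4, and the one directing cleavage of the C10–CH2 bond trans to the C4 bromine, is used.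
Remark (assumption): 1-bromo-N,N,2-trimethylprop-1-en-1-amine (step 17) is prepared beforehand from the commercial chloro analogue by halide exchange.

**Route**

Step 1
Reactants: 1 3-oxocyclobutane-1-carboxylic acid
Product: 2 methyl 3,3-dimethoxycyclobutane-1-carboxylate
Conditions: HC(OMe)3, MeOH, TsOH·H2O (cat.), reflux
Reagents that add atoms: trimethyl orthoformate COC(OC)OC; methanol CO
Why: Acid-catalysed ketalisation of the strained ketone and Fischer esterification run together, the orthoformate removing water; no stereocentre is involved.

Step 2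
Reactants: 2 methyl 3,3-dimethoxycyclobutane-1-carboxylate
Product: 3 N-methoxy-N-methyl-3,3-dimethoxycyclobutane-1-carboxamide
Conditions: MeNH(OMe)·HCl, i-PrMgCl, THF, −20 °C
Reagents that add atoms: N,O-dimethylhydroxylamine hydrochloride CNOC.Cl
Why: The chloromagnesium amide formed in the flask acylates at the ester carbonyl (ester aminolysis to an N-methoxy-N-methylamide), and the ketal is inert to base.

Step 3
Reactants: 3 N-methoxy-N-methyl-3,3-dimethoxycyclobutane-1-carboxamide
Product: 4 1-(3,3-dimethoxycyclobutyl)ethan-1-one
Conditions: MeMgBr, THF, 0 °C; aq. NH4Cl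
Reagents that add atoms: methylmagnesium bromide C[Mg]Br
Why: Ketone synthesis from an N-methoxy-N-methylamide: the magnesium-chelated adduct does not collapse before work-up, so only one methyl group is added.

Step 4
Reactants: 5 prenol (3-methylbut-2-en-1-ol)
Product: 6 (R)-2-bromo-3-chloro-3-methylbutan-1-ol
Conditions: NBS, ClTi(OiPr)3, chiral tridentate Schiff-base ligand (20 mol %), hexanes, −20 °C
Reagents that add atoms: N-bromosuccinimide O=C1CCC(=O)N1Br; chlorotitanium triisopropoxide CC(C)O[Ti](Cl)(OC(C)C)OC(C)C
Why: Catalytic enantioselective bromochlorination of an allylic alcohol: the titanium-bound alkoxide of 5 is brominated on the alkene face set by the chiral ligand, and titanium-bound chloride opens the bromonium ion anti at the tertiary carbon (Markovnikov), which sets the CHBr centre (future C4) as (R).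

Step 5
Reactants: 6 (R)-2-bromo-3-chloro-3-methylbutan-1-ol
Product: 7 (R)-2-bromo-3-chloro-3-methylbutyl trifluoromethanesulfonate
Conditions: Tf2O, 2,6-lutidine, CH2Cl2, −78 °C
Reagents that add atoms: trifluoromethanesulfonic anhydride O=S(=O)(OS(=O)(=O)C(F)(F)F)C(F)(F)F
Why: O-Sulfonylation of the primary alcohol leaves the CHBr centre untouched and gives an electrophile reactive enough for SN2 at a β-branched carbon; it is used at once.

Step 6
Reactants: 4 1-(3,3-dimethoxycyclobutyl)ethan-1-one; 7 (R)-2-bromo-3-chloro-3-methylbutyl trifluoromethanesulfonate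
Product: 9 (5R)-5-bromo-6-chloro-1-(3,3-dimethoxycyclobutyl)-6-methylheptan-1-one, via lithium enolate 8 (not isolated)
Conditions: LiN(i-Pr)2, THF, −78 °C; then 7, −78 to −30 °C
Reagents that add atoms: none
Why: Kinetic deprotonation occurs at the methyl group (the cyclobutyl methine is more hindered), and the lithium enolate displaces the primary triflate by SN2 (enolate C-alkylation), forming C2–C3 without touching the CHBr centre or the tertiary chloride.

Step 7
Reactants: 9 (5R)-5-bromo-6-chloro-1-(3,3-dimethoxycyclobutyl)-6-methylheptan-1-one
Product: 10 tert-butyl{[(5R)-5-bromo-6-chloro-1-(3,3-dimethoxycyclobutylidene)-6-methylheptyl]oxy}dimethylsilane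
Conditions: TBSOTf (1.1 equiv), Et3N, CH2Cl2, −20 to 0 °C
Reagents that add atoms: tert-butyldimethylsilyl trifluoromethanesulfonate CC(C)(C)[Si](C)(C)OS(=O)(=O)C(F)(F)F
Why: Soft enolisation (silyl triflate/amine) is expected to favour the more substituted cyclobutylidene enol ether, since an exocyclic double bond adds little strain to a four-membered ring; any C1=C2 regioisomer cannot close a six-membered ring in step 8 and returns 9, and no stereocentre is affected.

Step 8
Reactants: 10 tert-butyl{[(5R)-5-bromo-6-chloro-1-(3,3-dimethoxycyclobutylidene)-6-methylheptyl]oxy}dimethylsilane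
Product: 11 (8R)-8-bromo-2,2-dimethoxy-9,9-dimethylspiro[3.5]nonan-5-one
Conditions: (CF3)2CHOH, 2,6-di-tert-butyl-4-methylpyridine, 0 °C to rt
Reagents that add atoms: none
Why: Cation–olefin cyclisation of an enantioenriched vicinal bromochloride terminated by an enol silane: the ionising solvent cleaves the tertiary C5–Cl bond with anchimeric help from the anti C4 bromine, the C6 terminus of the enol silane opens the bridged bromonium ion at C5 (6-endo on the bromonium, enol-endo) to form C5–C6 and the quaternary spiro carbon, and loss of the silyl group returns the C1 ketone; C4 keeps (R) and C6 is not yet stereogenic.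

Step 9
Reactants: 11 (8R)-8-bromo-2,2-dimethoxy-9,9-dimethylspiro[3.5]nonan-5-one
Product: 12 (6R)-6-bromo-2,2-dimethoxy-5,5-dimethyl-9-methylidenespiro[3.5]nonane
Conditions: Cp2TiMe2, toluene/THF, 70 °C, dark
Reagents that add atoms: dimethyltitanocene C[Ti](C)(C1C=CC=C1)C1C=CC=C1
Why: Petasis methylenation: thermolysis of Cp2TiMe2 gives Cp2Ti=CH2, which converts hindered, enolisable ketones into methylene compounds through an oxatitanacyclobutane without base, so the ketal and the C4 bromide are preserved.

Step 10
Reactants: 12 (6R)-6-bromo-2,2-dimethoxy-5,5-dimethyl-9-methylidenespiro[3.5]nonane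
Product: 13 (6R)-6-bromo-5,5-dimethyl-9-methylidenespiro[3.5]nonan-2-one
Conditions: TsOH·H2O (cat.), acetone/H2O, rt
Reagents that add atoms: water O
Why: Acid-catalysed hydrolysis of the dimethyl ketal is far faster than protonation of the hindered 1,1-disubstituted alkene, so dilute acid at room temperature should free the symmetric cyclobutanone without alkene migration.

Step 11
Reactants: 13 (6R)-6-bromo-5,5-dimethyl-9-methylidenespiro[3.5]nonan-2-one; 14 1-(trimethylsilyl)propyne
Product: 15 (4R,6R)-4-bromo-5,5,9-trimethyl-1-methylidene-8-(trimethylsilyl)spiro[5.5]undec-8-en-10-one (overview locants)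
Conditions: Ni(cod)2 (10 mol %), chiral BINOL-derived phosphoramidite with a bis(1-phenylethyl)amino group (20 mol %), 14 (3 equiv), toluene, 60 °C
Reagents that add atoms: none
Why: Zerovalent nickel couples the cyclobutanone carbonyl and the alkyne oxidatively to an oxanickelacyclopentene with the methyl-bearing carbon (C9) bonded to C10 and the silyl-bearing carbon (C8) on nickel; strain-driven β-carbon elimination opens the four-membered ring to a seven-membered nickelacycle, and C(sp3)–C(sp2) reductive elimination forms C7–C8. The closest known reaction type is the nickel-catalysed intermolecular insertion of alkynes into 3,3-disubstituted cyclobutanones by C–C cleavage (formal [4+2]), including ligand-controlled desymmetrising variants. Ring B is therefore closed by ring enlargement, four-membered to six-membered through reductive elimination from the seven-membered nickelacycle, not by an end-to-end cyclisation. C6 becomes stereogenic because only one of the two diastereotopic C10–CH2 bonds is cut: the chiral ligand on nickel must select the methylene trans to the C4 bromine across ring A (it becomes C7), while the methylene cis to bromine stays on the carbonyl as C11; the axial/equatorial difference of the two methylenes on ring A adds a substrate bias that the choice of ligand antipode can match. Regiochemistry rests on the silyl group, which takes the nickel-bound position in the oxidative cyclisation, so that the methyl group ends at C9 next to the C10 carbonyl. The step also needs the neopentyl C4–Br bond and the exocyclic alkene to stay untouched, for which the fast reaction of the strained ketone, moderate temperature and excess alkyne are relied on.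

Step 12
Reactants: 15 (4R,6R)-4-bromo-5,5,9-trimethyl-1-methylidene-8-(trimethylsilyl)spiro[5.5]undec-8-en-10-one
Product: 16 (4R,6S)-4-bromo-5,5,9-trimethyl-1-methylidenespiro[5.5]undec-8-en-10-one
Conditions: Bu4NF·3H2O, THF, 0 °C to rt
Reagents that add atoms: none
Why: Fluoride-mediated protodesilylation of a vinylsilane: fluoride adds to silicon and the C8–Si bond is cleaved with protonation by water, helped by the electron-withdrawing enone; the C6 descriptor changes from R to S only because the priority of C7 drops.

Step 13
Reactants: 16 (4R,6S)-4-bromo-5,5,9-trimethyl-1-methylidenespiro[5.5]undec-8-en-10-one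
Product: 18 (4R,6S)-4-bromo-5,5,9-trimethyl-1-methylidenespiro[5.5]undec-9-en-10-yl trifluoromethanesulfonate, via lithium enolate 17 (not isolated)
Conditions: LiBH(s-Bu)3, THF, −78 °C; then PhNTf2, −78 °C to rt
Reagents that add atoms: N-phenylbis(trifluoromethanesulfonimide) O=S(=O)(N(c1ccccc1)S(=O)(=O)C(F)(F)F)C(F)(F)F
Why: LiBH(s-Bu)3 adds hydride to the unsubstituted β-carbon C8 of the 2-methylcyclohexenone (conjugate reduction), and the regiodefined enolate is O-sulfonylated, fixing the double bond at C9=C10; no other carbonyl is present and the hindered secondary bromide does not react with the hydride.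

Step 14
Reactants: 18 (4R,6S)-4-bromo-5,5,9-trimethyl-1-methylidenespiro[5.5]undec-9-en-10-yl trifluoromethanesulfonate
Product: 19 (4R,6S)-4-bromo-5,5,9-trimethyl-1-methylidenespiro[5.5]undec-9-ene
Conditions: Pd(OAc)2 (5 mol %), PPh3, HCO2H, n-Bu3N, DMF, 60 °C
Reagents that add atoms: none
Why: Palladium-catalysed formate reduction of an enol triflate: zerovalent palladium formed in the flask inserts into the vinyl C–O bond, formate exchange and loss of CO2 give a vinylpalladium hydride, and reductive elimination leaves the C9=C10 alkene in place; the unactivated secondary bromide and the exocyclic alkene are inert here.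

Step 15
Reactants: 19 (4R,6S)-4-bromo-5,5,9-trimethyl-1-methylidenespiro[5.5]undec-9-ene
Product: 20 (4R,6S,9R,10S)-4-bromo-9,10-epoxy-5,5,9-trimethyl-1-methylidenespiro[5.5]undecane
Conditions: mCPBA (1.0 equiv), NaHCO3, CH2Cl2, −20 to 0 °C
Reagents that add atoms: 3-chloroperoxybenzoic acid OOC(=O)c1cccc(Cl)c1
Why: Peracid epoxidation is faster at the trisubstituted C9=C10 alkene than at the hindered 1,1-disubstituted exocyclic alkene, and attack is expected on the ring B face anti to C1 (axial on ring B at the spiro centre, C5 with its methyl groups equatorial), giving the epoxide cis to C5 and so setting C9 and C10.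

Step 16
Reactants: 20 (4R,6S,9R,10S)-4-bromo-9,10-epoxy-5,5,9-trimethyl-1-methylidenespiro[5.5]undecane
Product: 21 (4R,6S,9R,10R)-4-bromo-10-chloro-5,5,9-trimethyl-1-methylidenespiro[5.5]undecan-9-ol
Conditions: LiCl, AcOH, THF, rt
Reagents that add atoms: lithium chloride [Li+].[Cl-]
Why: Chloride opens the epoxide by SN2 at the secondary carbon C10 with inversion under weakly acidic, non-ionising conditions, which is also the trans-diaxial (Fürst–Plattner) mode in the favoured chair, so C10 becomes (R) with chlorine cis to C1 and the tertiary C9 alcohol keeps its configuration; acetic acid is too weak to protonate the exocyclic alkene.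

Step 17
Reactants: 21 (4R,6S,9R,10R)-4-bromo-10-chloro-5,5,9-trimethyl-1-methylidenespiro[5.5]undecan-9-ol
Product: 22 (4R,6S,9R,10R)-4,9-dibromo-10-chloro-5,5,9-trimethyl-1-methylidenespiro[5.5]undecane (systematic locants: (2R,6S,8R,9R)-2,9-dibromo-8-chloro-1,1,9-trimethyl-5-methylidenespiro[5.5]undecane)
Conditions: 1-bromo-N,N,2-trimethylprop-1-en-1-amine, CH2Cl2, 0 °C to rt
Reagents that add atoms: 1-bromo-N,N,2-trimethylprop-1-en-1-amine CC(C)=C(Br)N(C)C
Why: Deoxybromination with an α-haloenamine under neutral conditions: the tertiary alcohol adds to the keteniminium form of the reagent, the alkoxy-iminium group leaves with anchimeric help from the anti-periplanar C10 chlorine, and bromide opens the chloronium ion at the tertiary carbon C9 on the face the oxygen occupied (net retention, trans Br/Cl); no free HBr forms, so the exocyclic alkene should survive.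

**Compound list**

1 | 3-oxocyclobutane-1-carboxylic acid | OC(=O)C1CC(=O)C1 | starting material
2 | methyl 3,3-dimethoxycyclobutane-1-carboxylate | COC(=O)C1CC(OC)(OC)C1 | intermediate
3 | N-methoxy-N-methyl-3,3-dimethoxycyclobutane-1-carboxamide | CON(C)C(=O)C1CC(OC)(OC)C1 | intermediate
4 | 1-(3,3-dimethoxycyclobutyl)ethan-1-one | CC(=O)C1CC(OC)(OC)C1 | intermediate
5 | prenol (3-methylbut-2-en-1-ol) | CC(C)=CCO | starting material
6 | (R)-2-bromo-3-chloro-3-methylbutan-1-ol | OC[C@@H](Br)C(C)(C)Cl | intermediate
7 | (R)-2-bromo-3-chloro-3-methylbutyl trifluoromethanesulfonate | O=S(=O)(OC[C@@H](Br)C(C)(C)Cl)C(F)(F)F | intermediate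
8 | lithium enolate of 4 (lithium 1-(3,3-dimethoxycyclobutyl)ethen-1-olate) | C=C(O[Li])C1CC(OC)(OC)C1 | intermediate (not isolated)
9 | (5R)-5-bromo-6-chloro-1-(3,3-dimethoxycyclobutyl)-6-methylheptan-1-one | COC1(OC)CC(C1)C(=O)CC[C@@H](Br)C(C)(C)Cl | intermediate
10 | tert-butyl{[(5R)-5-bromo-6-chloro-1-(3,3-dimethoxycyclobutylidene)-6-methylheptyl]oxy}dimethylsilane | COC1(OC)CC(=C(O[Si](C)(C)C(C)(C)C)CC[C@@H](Br)C(C)(C)Cl)C1 | intermediate
11 | (8R)-8-bromo-2,2-dimethoxy-9,9-dimethylspiro[3.5]nonan-5-one | O=C1CC[C@@H](Br)C(C)(C)C12CC(OC)(OC)C2 | intermediate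
12 | (6R)-6-bromo-2,2-dimethoxy-5,5-dimethyl-9-methylidenespiro[3.5]nonane | C=C1CC[C@@H](Br)C(C)(C)C12CC(OC)(OC)C2 | intermediate
13 | (6R)-6-bromo-5,5-dimethyl-9-methylidenespiro[3.5]nonan-2-one | C=C1CC[C@@H](Br)C(C)(C)C12CC(=O)C2 | intermediate
14 | 1-(trimethylsilyl)propyne | CC#C[Si](C)(C)C | starting material
15 | (4R,6R)-4-bromo-5,5,9-trimethyl-1-methylidene-8-(trimethylsilyl)spiro[5.5]undec-8-en-10-one | C=C1CC[C@@H](Br)C(C)(C)[C@]12CC([Si](C)(C)C)=C(C)C(=O)C2 | intermediate
16 | (4R,6S)-4-bromo-5,5,9-trimethyl-1-methylidenespiro[5.5]undec-8-en-10-one | C=C1CC[C@@H](Br)C(C)(C)[C@]12CC=C(C)C(=O)C2 | intermediate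
17 | lithium enolate from 16 (C9=C10 enolate) | C=C1CC[C@@H](Br)C(C)(C)[C@]12CCC(C)=C(O[Li])C2 | intermediate (not isolated)
18 | (4R,6S)-4-bromo-5,5,9-trimethyl-1-methylidenespiro[5.5]undec-9-en-10-yl trifluoromethanesulfonate | C=C1CC[C@@H](Br)C(C)(C)[C@]12CCC(C)=C(OS(=O)(=O)C(F)(F)F)C2 | intermediate
19 | (4R,6S)-4-bromo-5,5,9-trimethyl-1-methylidenespiro[5.5]undec-9-ene | C=C1CC[C@@H](Br)C(C)(C)[C@]12CCC(C)=CC2 | intermediate
20 | (4R,6S,9R,10S)-4-bromo-9,10-epoxy-5,5,9-trimethyl-1-methylidenespiro[5.5]undecane | C=C1CC[C@@H](Br)C(C)(C)[C@]12CC[C@@]3(C)O[C@H]3C2 | intermediate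
21 | (4R,6S,9R,10R)-4-bromo-10-chloro-5,5,9-trimethyl-1-methylidenespiro[5.5]undecan-9-ol | C=C1CC[C@@H](Br)C(C)(C)[C@]12CC[C@@](C)(O)[C@H](Cl)C2 | intermediate
22 | (4R,6S,9R,10R)-4,9-dibromo-10-chloro-5,5,9-trimethyl-1-methylidenespiro[5.5]undecane | C=C1CC[C@@H](Br)C(C)(C)[C@]12CC[C@@](C)(Br)[C@H](Cl)C2 | target

**Step count**

Total: 17 steps. Longest linear sequence: 15 steps (steps 1–3 and 6–17, from 1).

**Steps most likely to fail**

Step 11 (key step). Zerovalent nickel may cleave the C4–Br bond by halogen abstraction, the alkyne may oligomerise instead of coupling with the ketone, or the two diastereotopic acyl–CH2 bonds may be cut without discrimination so that C6 forms as a mixture. The fallback sets out from 13 and comes back at 16, enlarging the ring stepwise by polar chemistry. A desymmetrising Baeyer–Villiger oxidation of 13 (aqueous H2O2, chiral BINOL-derived phosphoric acid, CHCl3, −40 °C; the alkene is inert to H2O2), in which the methylene trans to bromine migrates, gives the spiro γ-lactone F1. Opening with Me2AlN(OMe)Me gives the hydroxy N-methoxy-N-methylamide F2. Dess–Martin oxidation gives the aldehyde F3. Wittig reaction with Ph3P=CHOMe gives the enol ether F4, which introduces C8. EtMgBr gives the ethyl ketone F5, which introduces C9 and its methyl group. Dilute aqueous HCl in THF frees the keto aldehyde F6, and KOH in MeOH closes ring B by intramolecular aldol condensation of C9 onto C8 with dehydration to 16.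

Step 8. The enol ether of step 7 may form largely as the C1=C2 regioisomer, the silyl enol ether may be protodesilylated by the solvent before the C5–Cl bond ionises, or the cation may be captured at oxygen or by solvent, or lose a proton. The fallback sets out from 9 and comes back at 11; it blocks C2 and uses a more nucleophilic diene terminator. Formylation of the kinetic C2 enolate of 9 (LiN(i-Pr)2, then CF3CH2OCHO, THF, −78 °C) gives the 2-(hydroxymethylene) ketone F7, in which C6 is the only enolisable position left. Double silylation (TBSOTf, Et3N, CH2Cl2) gives the 1,3-bis(silyloxy)diene F8, whose nucleophilic terminus is C6. The same ionisation in (CF3)2CHOH gives the spiro silyloxymethylene ketone F9. K2CO3 in MeOH then removes the blocking group by desilylation and retro-Claisen deformylation to give 11.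

Step 17. Ionisation of the tertiary C9 centre may end in loss of a proton (elimination to an allylic chloride) instead of bromide capture, or capture may occur without control by the chlorine, giving the C9 epimer. The fallback sets out from 21 and comes back at 22; it separates activation from ionisation. Trifluoroacetylation ((CF3CO)2O, pyridine, CH2Cl2, 0 °C) gives the tertiary trifluoroacetate F10. F10 is ionised in (CF3)2CHOH buffered with 2,6-di-tert-butyl-4-methylpyridine in the presence of Bu4NBr, so that the chloronium ion formed by the anti chlorine is opened by bromide at C9 in a strongly ionising, non-basic medium.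

**Further compounds**

F1 | step 11 | spiro γ-lactone (C10 lactone carbonyl, ring oxygen on C7) | C=C1CC[C@@H](Br)C(C)(C)[C@]12COC(=O)C2
F2 | step 11 | hydroxy N-methoxy-N-methylamide (C7 CH2OH, C10 amide) | C=C1CC[C@@H](Br)C(C)(C)[C@@]1(CO)CC(=O)N(C)OC
F3 | step 11 | aldehyde N-methoxy-N-methylamide (C7 CHO) | C=C1CC[C@@H](Br)C(C)(C)[C@@]1(C=O)CC(=O)N(C)OC
F4 | step 11 | methyl enol ether N-methoxy-N-methylamide (C7=C8 enol ether, E/Z mixture) | C=C1CC[C@@H](Br)C(C)(C)[C@@]1(C=COC)CC(=O)N(C)OC
F5 | step 11 | methyl enol ether ethyl ketone | C=C1CC[C@@H](Br)C(C)(C)[C@@]1(C=COC)CC(=O)CC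
F6 | step 11 | keto aldehyde (C8 aldehyde, C10 ethyl ketone) | C=C1CC[C@@H](Br)C(C)(C)[C@@]1(CC=O)CC(=O)CC
F7 | step 8 | 2-(hydroxymethylene) derivative of 9 | COC1(OC)CC(C1)C(=O)C(=CO)C[C@@H](Br)C(C)(C)Cl
F8 | step 8 | 1,3-bis(tert-butyldimethylsilyloxy)diene from F7 | COC1(OC)CC(=C(O[Si](C)(C)C(C)(C)C)C(=CO[Si](C)(C)C(C)(C)C)C[C@@H](Br)C(C)(C)Cl)C1
F9 | step 8 | spiro 6-(silyloxymethylene) ketone (C2-blocked 11) | O=C1C(=CO[Si](C)(C)C(C)(C)C)C[C@@H](Br)C(C)(C)C12CC(OC)(OC)C2
F10 | step 17 | tertiary trifluoroacetate of 21 | C=C1CC[C@@H](Br)C(C)(C)[C@]12CC[C@@](C)(OC(=O)C(F)(F)F)[C@H](Cl)C2
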